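**Retrosynthetic overview**

1. Locants: oxolane O1, C2 (bears the carbinol carbon Cα), C3 (4-methoxyphenyl), C4 (OH, oxygen O4), C5 (CH2). Target 17 ⇐ ketone 16 (Cα–OH by chelation-controlled hydride addition) ⇐ bicyclic ether 15 (oxidative opening of a Cα–O4 benzylic ether).
2. 15 ⇐ acyclic α-acetoxy ether 12 by an intramolecular (3+2) cycloaddition of the carbonyl ylide C5–O1–C2 to the Z-enol ether C3=C4. Bonds C2–C3 and C5–C4, the oxolane ring and a temporary second five-membered ring (C2, Cα, O4, C4, C3) form together; the temporary ring is opened in step 9.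
3. Enabling feature: the ring oxygen O1 with its two carbons C2 and C5 is a latent carbonyl ylide, and Cα on C2 and O4 on C4 stand 1,3-cis on the oxolane. O4 can therefore be lent to Cα as a one-atom bridge (a 3,4-dimethoxybenzylic ether, giving a 2,5-dioxabicyclo[2.2.1]heptane), which excludes the other regiochemistry and forces the all-cis ring.
4. 12 ⇐ (trimethylsilyl)methyl ester 10 (reductive acetylation) ⇐ Chan–Lam O-alkenylation of mandelate 6 (from veratrole, ethyl chlorooxoacetate and asymmetric transfer hydrogenation) with Z-alkenyltrifluoroborate 9 (from 4-ethynylanisole).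
5. Stereochemistry: one catalytically set centre (Cα, S) is relayed to C2, C3 and C4 in the cycloaddition, erased by the oxidative opening, and rewritten as R under control of C2.

Key step: step 8

Remark: the configuration delivered in step 2 is assigned by the accepted aryl-under-arene model of the TsDPEN ruthenium catalysts; C2 of 11, 12 and 13 is an epimer mixture that converges in the ylide.

**Route**

Step 1
Reactants: 1 1,2-dimethoxybenzene (veratrole); 2 ethyl chlorooxoacetate
Product: 3 ethyl 2-(3,4-dimethoxyphenyl)-2-oxoacetate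
Conditions: AlCl3 (1.2 equiv), CH2Cl2, 0 °C to rt
Reagents that add atoms: none
Why: Friedel–Crafts acylation; the electrophile should enter para to a methoxy group (position 4), the unhindered activated site, and no stereocentre is formed.

Step 2
Reactants: 3 ethyl 2-(3,4-dimethoxyphenyl)-2-oxoacetate
Product: 4 ethyl (2S)-2-(3,4-dimethoxyphenyl)-2-hydroxyacetate
Conditions: RuCl(p-cymene)[(R,R)-TsDPEN] (0.5 mol %), HCO2H–Et3N (5:2), DMF, rt
Reagents that add atoms: none
Why: Noyori-type asymmetric transfer hydrogenation of an aryl ketone; the catalyst sets Cα, expected (S) when the aryl group lies under the arene ligand (CH–π model).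

Step 3
Reactants: 4 ethyl (2S)-2-(3,4-dimethoxyphenyl)-2-hydroxyacetate; 5 (trimethylsilyl)methanol
Product: 6 (trimethylsilyl)methyl (2S)-2-(3,4-dimethoxyphenyl)-2-hydroxyacetate
Conditions: Ti(OEt)4 (10 mol %), 5 (3 equiv), toluene, 90 °C, ethanol removed over molecular sieves 4 Å
Reagents that add atoms: none
Why: titanate-catalysed transesterification is neutral enough to leave the α-hydroxy ester centre untouched, and the primary alcohol in excess should outcompete the hindered benzylic hydroxyl.

Step 4
Reactants: 7 1-ethynyl-4-methoxybenzene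
Product: 8 2-[(Z)-2-(4-methoxyphenyl)ethenyl]-4,4,5,5-tetramethyl-1,3,2-dioxaborolane
Conditions: [Rh(cod)Cl]2 (1.5 mol %), P(i-Pr)3 (6 mol %), Et3N, pinacolborane (limiting, 7 in 1.2-fold excess), cyclohexane, rt
Reagents that add atoms: pinacolborane, CC1(C)OBOC1(C)C
Why: rhodium-catalysed trans-hydroboration of a terminal alkyne through a vinylidene complex should give the anti-Markovnikov Z-alkenylboronate (boron and aryl cis).

Step 5
Reactants: 8 2-[(Z)-2-(4-methoxyphenyl)ethenyl]-4,4,5,5-tetramethyl-1,3,2-dioxaborolane
Product: 9 potassium trifluoro[(Z)-2-(4-methoxyphenyl)ethenyl]borate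
Conditions: KHF2 (4 equiv), MeOH–H2O, rt
Reagents that add atoms: potassium hydrogen difluoride, [K+].F[H-]F
Why: standard conversion of a pinacol boronate into the trifluoroborate salt, with no change at the alkene.

Step 6
Reactants: 6 (trimethylsilyl)methyl (2S)-2-(3,4-dimethoxyphenyl)-2-hydroxyacetate; 9 potassium trifluoro[(Z)-2-(4-methoxyphenyl)ethenyl]borate (2 equiv)
Product: 10 (trimethylsilyl)methyl (2S)-2-(3,4-dimethoxyphenyl)-2-{[(Z)-2-(4-methoxyphenyl)ethenyl]oxy}acetate
Conditions: Cu(OAc)2·H2O (10 mol %), DMAP (20 mol %), molecular sieves 4 Å, O2 (1 atm), CH2Cl2, rt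
Reagents that add atoms: none
Why: Chan–Lam-type oxidative C–O coupling of an aliphatic alcohol with an alkenyltrifluoroborate; alkenyl transfer at copper should keep the Z geometry, and the neutral conditions at rt should leave Cα untouched.

Step 7
Reactants: 10 (trimethylsilyl)methyl (2S)-2-(3,4-dimethoxyphenyl)-2-{[(Z)-2-(4-methoxyphenyl)ethenyl]oxy}acetate
Product: 12 (2S)-2-(3,4-dimethoxyphenyl)-2-{[(Z)-2-(4-methoxyphenyl)ethenyl]oxy}-1-[(trimethylsilyl)methoxy]ethyl acetate (both C1 epimers), via aluminium hemiacetal 11 (not isolated)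
Conditions: i-Bu2AlH (1.2 equiv), CH2Cl2, −78 °C; then pyridine, DMAP, Ac2O, −78 to 0 °C
Reagents that add atoms: acetic anhydride, CC(=O)OC(C)=O
Why: reductive acetylation of an ester; the chelated tetrahedral aluminium hemiacetal is stable at −78 °C and is acetylated in situ to the α-acetoxy ether, whose new centre (the later C2) becomes planar in step 8.

Step 8
Reactants: 12 (2S)-2-(3,4-dimethoxyphenyl)-2-{[(Z)-2-(4-methoxyphenyl)ethenyl]oxy}-1-[(trimethylsilyl)methoxy]ethyl acetate
Product: 15 (1S,3S,4S,7R)-3-(3,4-dimethoxyphenyl)-7-(4-methoxyphenyl)-2,5-dioxabicyclo[2.2.1]heptane, via α-bromo ether 13 (not isolated), via carbonyl ylide 14 (not isolated)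
Conditions: Me3SiBr (1.05 equiv), 2,6-di-tert-butyl-4-methylpyridine (0.3 equiv), CH2Cl2, −78 to −40 °C; then added slowly to CsF (5 equiv) in MeCN (final 0.005 M), −40 °C to rt
Reagents that add atoms: none
Why: Proposed new method: bromotrimethylsilane exchanges the acetate of 12 for bromide, fluoride then removes the silyl group from C5 while bromide leaves C2 (1,3-elimination across C5–O1–C2), and the non-stabilised carbonyl ylide 14, in the sickle form with Cα syn to C5, adds in one suprafacial (3+2) event across the tethered Z-enol ether C3=C4. The closest known reactions are the fluoride-induced generation of carbonyl ylides from α-haloalkyl silylmethyl ethers, so far trapped between two molecules, and the bridged intramolecular cycloadditions of but-3-enyl nitrones and of rhodium-derived carbonyl ylides; the transfer to an enol ether on a two-atom tether is the untested part. The oxolane ring (O1, C2, C3, C4, C5) closes by the two new bonds C2–C3 and C5–C4, and the temporary ring (C2, Cα, O4, C4, C3) closes through the same C2–C3 bond in the bridged mode; the fused mode would need a four-membered ring, so the tether fixes the regiochemistry. C3 and C4 keep the cis relation of the Z-alkene because the addition is concerted, C2 must be cis to O4 because both sit on the same bridge, and the absolute sense of all three is set by Cα, whose aryl group should take the endo position, away from the 4-methoxyphenyl group on C3 that points over the Cα–O4 bridge. The step therefore needs only facial selectivity (aryl endo against exo at Cα, which becomes the enantiomeric purity after step 9 and can be completed by chromatography of the diastereomers of 15), and it needs desilylation to outrun ionic capture of C2 by C3, which the stepwise 5-endo geometry, the cold halide exchange and high dilution should disfavour.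

Step 9
Reactants: 15 (1S,3S,4S,7R)-3-(3,4-dimethoxyphenyl)-7-(4-methoxyphenyl)-2,5-dioxabicyclo[2.2.1]heptane
Product: 16 (3,4-dimethoxyphenyl)[(2S,3R,4S)-4-hydroxy-3-(4-methoxyphenyl)oxolan-2-yl]methanone
Conditions: DDQ (1.3 equiv), CH2Cl2–aqueous phosphate buffer pH 7 (10:1), 0 °C
Reagents that add atoms: water, O
Why: oxidative cleavage of an electron-rich benzylic ether (3,4-dimethoxybenzyl type): hydride abstraction at Cα, addition of water and collapse of the hemiketal should give the aryl ketone and free O4–H, while the ring centres are untouched and the neutral buffer guards C2 against epimerisation.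

Step 10
Reactants: 16 (3,4-dimethoxyphenyl)[(2S,3R,4S)-4-hydroxy-3-(4-methoxyphenyl)oxolan-2-yl]methanone
Product: 17 (3S,4R,5S)-5-[(R)-(3,4-dimethoxyphenyl)(hydroxy)methyl]-4-(4-methoxyphenyl)oxolan-3-ol (target)
Conditions: Zn(BH4)2 (1.5 equiv), Et2O, −40 to −10 °C; aqueous NH4Cl
Reagents that add atoms: none
Why: Cram-chelate reduction of an α-alkoxy ketone: zinc bridges the ketone oxygen and O1 (O4–H on the same face can join the chelate), and hydride should add from the side of C2–H, away from C3 and its aryl group, to give the (R)-carbinol, anti to O1.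

**Compound list**

1 | 1,2-dimethoxybenzene | COc1ccccc1OC | starting material
2 | ethyl chlorooxoacetate | CCOC(=O)C(=O)Cl | starting material
3 | ethyl 2-(3,4-dimethoxyphenyl)-2-oxoacetate | CCOC(=O)C(=O)c1ccc(OC)c(OC)c1 | intermediate
4 | ethyl (2S)-2-(3,4-dimethoxyphenyl)-2-hydroxyacetate | CCOC(=O)[C@@H](O)c1ccc(OC)c(OC)c1 | intermediate
5 | (trimethylsilyl)methanol | C[Si](C)(C)CO | starting material
6 | (trimethylsilyl)methyl (2S)-2-(3,4-dimethoxyphenyl)-2-hydroxyacetate | C[Si](C)(C)COC(=O)[C@@H](O)c1ccc(OC)c(OC)c1 | intermediate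
7 | 1-ethynyl-4-methoxybenzene | COc1ccc(C#C)cc1 | starting material
8 | 2-[(Z)-2-(4-methoxyphenyl)ethenyl]-4,4,5,5-tetramethyl-1,3,2-dioxaborolane | COc1ccc(/C=C\B2OC(C)(C)C(C)(C)O2)cc1 | intermediate
9 | potassium trifluoro[(Z)-2-(4-methoxyphenyl)ethenyl]borate | COc1ccc(/C=C\[B-](F)(F)F)cc1.[K+] | intermediate
10 | (trimethylsilyl)methyl (2S)-2-(3,4-dimethoxyphenyl)-2-{[(Z)-2-(4-methoxyphenyl)ethenyl]oxy}acetate | C[Si](C)(C)COC(=O)[C@@H](O/C=C\c1ccc(OC)cc1)c1ccc(OC)c(OC)c1 | intermediate
11 | {(2S)-2-(3,4-dimethoxyphenyl)-2-{[(Z)-2-(4-methoxyphenyl)ethenyl]oxy}-1-[(trimethylsilyl)methoxy]ethoxy}bis(2-methylpropyl)aluminium (aluminium hemiacetal, not isolated) | C[Si](C)(C)COC(O[Al](CC(C)C)CC(C)C)[C@@H](O/C=C\c1ccc(OC)cc1)c1ccc(OC)c(OC)c1 | intermediate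
12 | (2S)-2-(3,4-dimethoxyphenyl)-2-{[(Z)-2-(4-methoxyphenyl)ethenyl]oxy}-1-[(trimethylsilyl)methoxy]ethyl acetate (both C1 epimers) | C[Si](C)(C)COC(OC(C)=O)[C@@H](O/C=C\c1ccc(OC)cc1)c1ccc(OC)c(OC)c1 | intermediate
13 | {[(2S)-1-bromo-2-(3,4-dimethoxyphenyl)-2-{[(Z)-2-(4-methoxyphenyl)ethenyl]oxy}ethoxy]methyl}trimethylsilane (α-bromo ether, not isolated) | C[Si](C)(C)COC(Br)[C@@H](O/C=C\c1ccc(OC)cc1)c1ccc(OC)c(OC)c1 | intermediate
14 | carbonyl ylide C5H2–O1–C2H carrying the (S)-Cα stereocentre and the Z-enol ether (not isolated) | [CH2-][O+]=C[C@@H](O/C=C\c1ccc(OC)cc1)c1ccc(OC)c(OC)c1 | intermediate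
15 | (1S,3S,4S,7R)-3-(3,4-dimethoxyphenyl)-7-(4-methoxyphenyl)-2,5-dioxabicyclo[2.2.1]heptane | COc1ccc([C@H]2[C@H]3[C@H](c4ccc(OC)c(OC)c4)O[C@@H]2CO3)cc1 | intermediate
16 | (3,4-dimethoxyphenyl)[(2S,3R,4S)-4-hydroxy-3-(4-methoxyphenyl)oxolan-2-yl]methanone | COc1ccc([C@H]2[C@@H](C(=O)c3ccc(OC)c(OC)c3)OC[C@H]2O)cc1 | intermediate
17 | (3S,4R,5S)-5-[(R)-(3,4-dimethoxyphenyl)(hydroxy)methyl]-4-(4-methoxyphenyl)oxolan-3-ol | COc1ccc([C@H]2[C@@H]([C@H](O)c3ccc(OC)c(OC)c3)OC[C@H]2O)cc1 | target

**Step count**

Total steps: 10. Longest linear sequence: 8 (steps 1, 2, 3, 6, 7, 8, 9, 10); steps 4 and 5 form the side branch.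

**Steps most likely to fail**

Step 8 (proposed method). The bromo ether may lose HBr towards the conjugated enol ether or be captured at C2 by the enol ether carbon C3 before desilylation. The ylide may close to the oxirane or shift the hydrogen of Cα. Facial selectivity at Cα may be incomplete. The fallback uses known chemistry and a stabilised instead of a non-stabilised ylide. It sets out from 10: i-Bu2AlH at −78 °C with aqueous work-up should give (2S)-2-(3,4-dimethoxyphenyl)-2-{[(Z)-2-(4-methoxyphenyl)ethenyl]oxy}acetaldehyde F1. Slow addition of ethyl diazoacetate to F1 and Rh2(OAc)4 (1 mol %) in CH2Cl2 should form the ester-stabilised carbonyl ylide F2 at the aldehyde oxygen, an electrophilic dipole matched to the enol ether. F2 should undergo the same bridged cycloaddition to the 6-ethoxycarbonyl derivative of the bicycle F3. LiOH in aqueous THF should give the carboxylic acid F4. Barton decarboxylation (N-hydroxypyridine-2-thione and DCC to the thiohydroxamate ester F5, then t-BuSH under visible light) removes the carboxyl group from C5, which is CH2 in the target. The fallback comes back to the route at 15.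

Step 6. The oxidative coupling may stall on the hindered, electron-poor secondary alcohol while the alkenylborate is lost by protodeboronation or homocoupling, or the alkene may isomerise. The fallback replaces the oxidative coupling of a boron reagent by an Ullmann-type coupling of a vinyl halide. Stork–Zhao olefination of commercial 4-methoxybenzaldehyde ([Ph3PCH2I]I, NaN(SiMe3)2, THF, −78 °C) should give 1-[(Z)-2-iodoethenyl]-4-methoxybenzene F6. F6 is coupled with 6 (CuI, 3,4,7,8-tetramethyl-1,10-phenanthroline, Cs2CO3, toluene, 80 °C) with retention of the alkene geometry. The fallback sets out from 6 and comes back at 10.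

Step 10. Facial selectivity may be poor if non-chelated or O4-directed hydride delivery competes with the zinc chelate, and C2 may epimerise before reduction. The fallback replaces substrate control by reagent control: Corey–Bakshi–Shibata reduction of 16 with (R)-2-methyl-CBS-oxazaborolidine and BH3·SMe2 in THF at −20 °C. The catalyst antipode is chosen so that, with the aryl group as the larger substituent, hydride adds to the face that gives the (R)-carbinol. The fallback sets out from 16, comes back at 17 and makes no new compound.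

**Further compounds**

F1 | step 8 | (2S)-2-(3,4-dimethoxyphenyl)-2-{[(Z)-2-(4-methoxyphenyl)ethenyl]oxy}acetaldehyde | O=C[C@@H](O/C=C\c1ccc(OC)cc1)c1ccc(OC)c(OC)c1
F2 | step 8 | ester-stabilised carbonyl ylide from F1 and ethyl diazoacetate (not isolated) | CCOC(=O)[CH-][O+]=C[C@@H](O/C=C\c1ccc(OC)cc1)c1ccc(OC)c(OC)c1
F3 | step 8 | ethyl 3-(3,4-dimethoxyphenyl)-7-(4-methoxyphenyl)-2,5-dioxabicyclo[2.2.1]heptane-6-carboxylate, ring configuration as in 15, both C6 epimers | COc1ccc([C@H]2[C@H]3[C@H](c4ccc(OC)c(OC)c4)O[C@@H]2C(C(=O)OCC)O3)cc1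
F4 | step 8 | 3-(3,4-dimethoxyphenyl)-7-(4-methoxyphenyl)-2,5-dioxabicyclo[2.2.1]heptane-6-carboxylic acid, ring configuration as in 15 | COc1ccc([C@H]2[C@H]3[C@H](c4ccc(OC)c(OC)c4)O[C@@H]2C(C(=O)O)O3)cc1
F5 | step 8 | 2-thioxopyridin-1(2H)-yl ester of F4 (Barton ester) | COc1ccc([C@H]2[C@H]3[C@H](c4ccc(OC)c(OC)c4)O[C@@H]2C(C(=O)ON5C=CC=CC5=S)O3)cc1
F6 | step 6 | 1-[(Z)-2-iodoethenyl]-4-methoxybenzene | COc1ccc(/C=C\I)cc1
F0 | step 10 | none | none
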